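## Retrosynthetic overview

- Target 24, (3R,6R,3'R,6'R)-ε,ε-carotene-3,3'-diol, is C2-symmetric: both C-11=C-12 bonds are cut (double Wittig) into two C15 phosphonium salts 21 and the C10 dialdehyde 22. Salt 21 comes from ring alcohol 17 by cross-metathesis, vinyl addition and salt formation.
- The six-membered ring is formed once, in step 10 (both rings of 24 come from the same ring alcohol). The C-2 methylene is joined to the carbinol carbon C-3 by intramolecular alkylchromium addition of a neopentylic iodide to the (Z)-enal of 13, and C-3 is then inverted (Mitsunobu).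
- Enabling feature: C-2 is a CH2 on the quaternary C-1 (no β-hydrogen, no 3-exo or 5-exo radical acceptor). C-3 is an allylic carbinol carbon on the (Z)-C-4=C-5 ring alkene, so it can be an enal carbon that this alkene holds next to C-2.
- C-6 and the quaternary C-1 are set together beforehand by iridium-catalysed asymmetric allylic alkylation of dienyl carbonate 6 with the isobutyrate ketene acetal 7. Carbonate 6 comes from (2Z)-3-methylpent-2-en-4-yn-1-ol 1.

Key step: step 10

Remark: locants C-1 to C-15 follow carotenoid numbering (C-1 gem-dimethyl carbon, C-2 ring methylene, C-3 carbinol carbon, C-6 ring carbon bearing the chain).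
Assumption: the facial sense of the iridium catalyst in step 5 follows the usual model for monosubstituted allyl carbonates; the ligand enantiomer to be used is the one that leads to (3S)-8.

## Route

Step 1
Reactants: 1 (2Z)-3-methylpent-2-en-4-yn-1-ol
Product: 2 tert-butyl(dimethyl){[(2Z)-3-methylpent-2-en-4-yn-1-yl]oxy}silane
Conditions: TBSCl, imidazole, CH2Cl2, 0 °C to rt
Reagents that add atoms: tert-butyl(chloro)dimethylsilane, CC(C)(C)[Si](C)(C)Cl
Why: Silylation of the primary allylic alcohol masks the future C-3 oxygen so that it can later be told apart from the second primary hydroxyl made in step 2.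

Step 2
Reactants: 2 tert-butyl(dimethyl){[(2Z)-3-methylpent-2-en-4-yn-1-yl]oxy}silane
Product: 4 (4Z)-6-{[tert-butyl(dimethyl)silyl]oxy}-4-methylhex-4-en-2-yn-1-ol, via lithium acetylide 3 (not isolated)
Conditions: n-BuLi, THF, −78 °C; (CH2O)n, −78 °C to rt; H2O
Reagents that add atoms: n-butyllithium, [Li]CCCC (lithium stays in 3 only); formaldehyde from paraformaldehyde, C=O
Why: Deprotonation of the terminal alkyne and addition of the acetylide to formaldehyde (alkynylation of an aldehyde) adds the carbon that becomes C-8.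

Step 3
Reactants: 4 (4Z)-6-{[tert-butyl(dimethyl)silyl]oxy}-4-methylhex-4-en-2-yn-1-ol
Product: 5 (2E,4Z)-6-{[tert-butyl(dimethyl)silyl]oxy}-4-methylhexa-2,4-dien-1-ol
Conditions: NaAlH2(OCH2CH2OMe)2, THF, 0 °C to rt; aq. potassium sodium tartrate
Reagents that add atoms: none
Why: Hydroxyl-directed trans-hydroalumination of the propargylic alcohol should give the (E)-allylic alcohol only, and the (Z)-trisubstituted alkene and the silyl ether are not touched.

Step 4
Reactants: 5 (2E,4Z)-6-{[tert-butyl(dimethyl)silyl]oxy}-4-methylhexa-2,4-dien-1-ol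
Product: 6 (2E,4Z)-6-{[tert-butyl(dimethyl)silyl]oxy}-4-methylhexa-2,4-dien-1-yl methyl carbonate
Conditions: ClCO2Me, pyridine, CH2Cl2, 0 °C
Reagents that add atoms: methyl chloroformate, COC(=O)Cl
Why: Acylation of the primary alcohol gives the allylic carbonate that serves as leaving group and internal methoxide source in step 5.

Step 5
Reactants: 6 (2E,4Z)-6-{[tert-butyl(dimethyl)silyl]oxy}-4-methylhexa-2,4-dien-1-yl methyl carbonate; 7 [(1-methoxy-2-methylprop-1-en-1-yl)oxy](trimethyl)silane
Product: 8 methyl (3S)-3-[(2Z)-4-{[tert-butyl(dimethyl)silyl]oxy}but-2-en-2-yl]-2,2-dimethylpent-4-enoate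
Conditions: [Ir(cod)Cl]2 (2 mol %), O,O'-(1,1'-binaphthalene-2,2'-diyl)-N,N-bis(1-phenylethyl)phosphoramidite (4 mol %, single enantiomer, pre-activated with n-PrNH2), 7 (2 equiv), THF, 25 to 40 °C
Reagents that add atoms: none
Why: Iridium-catalysed asymmetric allylic alkylation: the carbonate ionises to a monosubstituted allyl–iridium complex, and the ketene acetal (desilylated by the released methoxide) should attack its substituted terminus on the face fixed by the ligand, which sets C-6 and builds the quaternary C-1 at once, while the trisubstituted allylic silyl ether cannot ionise.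

Step 6
Reactants: 8 methyl (3S)-3-[(2Z)-4-{[tert-butyl(dimethyl)silyl]oxy}but-2-en-2-yl]-2,2-dimethylpent-4-enoate
Product: 9 (3S)-3-[(2Z)-4-{[tert-butyl(dimethyl)silyl]oxy}but-2-en-2-yl]-2,2-dimethylpent-4-en-1-ol
Conditions: LiAlH4, Et2O, 0 °C; H2O
Reagents that add atoms: none
Why: Hydride reduction of the hindered ester gives the neopentylic alcohol (the future C-2) and leaves alkenes and silyl ether alone.

Step 7
Reactants: 9 (3S)-3-[(2Z)-4-{[tert-butyl(dimethyl)silyl]oxy}but-2-en-2-yl]-2,2-dimethylpent-4-en-1-ol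
Product: 11 tert-butyl{[(2Z,4S)-4-(1-iodo-2-methylpropan-2-yl)-3-methylhexa-2,5-dien-1-yl]oxy}dimethylsilane, via neopentylic triflate 10 (not isolated)
Conditions: Tf2O, 2,6-lutidine, CH2Cl2, −78 °C; then NaI, DMF, rt
Reagents that add atoms: trifluoromethanesulfonic anhydride, O=S(=O)(OS(=O)(=O)C(F)(F)F)C(F)(F)F (triflyl group stays in 10 only); sodium iodide, [Na+].[I-]
Why: Triflation followed by SN2 displacement with iodide is chosen because a neopentylic carbon needs the triflate leaving group to be substituted at rt, and neither alkene can assist ionisation through a favourable ring size.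

Step 8
Reactants: 11 tert-butyl{[(2Z,4S)-4-(1-iodo-2-methylpropan-2-yl)-3-methylhexa-2,5-dien-1-yl]oxy}dimethylsilane
Product: 12 (2Z,4S)-4-(1-iodo-2-methylpropan-2-yl)-3-methylhexa-2,5-dien-1-ol
Conditions: Bu4NF, AcOH, THF, 0 °C to rt
Reagents that add atoms: none
Why: Buffered fluoride desilylation frees the allylic alcohol, and the neopentylic iodide can undergo neither substitution nor elimination (no β-hydrogen).

Step 9
Reactants: 12 (2Z,4S)-4-(1-iodo-2-methylpropan-2-yl)-3-methylhexa-2,5-dien-1-ol
Product: 13 (2Z,4S)-4-(1-iodo-2-methylpropan-2-yl)-3-methylhexa-2,5-dienal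
Conditions: MnO2, CH2Cl2, 0 °C to rt, dark; used at once
Reagents that add atoms: none
Why: Allylic oxidation with MnO2 is neutral and heterogeneous, should keep the (Z)-enal geometry (as in nerol to neral) and should not disturb the iodide or the acidic, doubly allylic C-6–H.

Step 10
Reactants: 13 (2Z,4S)-4-(1-iodo-2-methylpropan-2-yl)-3-methylhexa-2,5-dienal
Product: 15 (1S,4R)-4-ethenyl-3,5,5-trimethylcyclohex-2-en-1-ol, via alkylchromium dichloride 14 (not isolated)
Conditions: CrCl2 (5 equiv), cobalt phthalocyanine Co(C32H16N8) (10 mol %), DMF, rt, 0.02 M, slow addition of 13, dark; H2O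
Reagents that add atoms: chromium dichloride, Cl[Cr]Cl (its atoms stay in 14 only, not in 15)
Why: Monovalent cobalt, formed from the phthalocyanine complex by divalent chromium, should activate the neopentylic C-2–I bond, the primary C-2 radical is captured by divalent chromium to give the alkyl–trivalent chromium species 14, and this adds to the aldehyde carbon C-3 in a 6-exo-trig closure that forms the C-2–C-3 bond and the ring. The closest known reaction type is the cobalt-catalysed alkyl Nozaki–Hiyama–Kishi reaction of primary alkyl iodides with aldehydes, together with ring-closing Nozaki–Hiyama–Kishi reactions of alkenyl halides. The new stereocentre C-3 is controlled by C-6 through a half-chair transition state in which the forming chromium alkoxide is pseudo-equatorial (a pseudo-axial oxygen would meet the axial methyl on C-1 in a 1,3-diaxial contact) and the vinyl group on C-6 is pseudo-axial (avoiding A(1,2) strain with the C-5 methyl), so oxygen and vinyl should end on the same ring face, that is the (3S,6R) cis alcohol 15, which step 11 inverts. The step needs 1,2-addition without radical side paths: alkylchromium reagents add only to the aldehyde carbon, and the C-2 radical has no β-hydrogen on C-1 and only 4-exo or 5-endo modes towards the two alkenes, so capture by chromium should win. The (Z)-geometry of the C-4=C-5 alkene is what brings C-2 and C-3 within reach, and the neutral aprotic medium should spare both this geometry and the C-6 stereocentre.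

Step 11
Reactants: 15 (1S,4R)-4-ethenyl-3,5,5-trimethylcyclohex-2-en-1-ol
Product: 17 (1R,4R)-4-ethenyl-3,5,5-trimethylcyclohex-2-en-1-ol, via 4-nitrobenzoate ester 16 (not isolated)
Conditions: PPh3, DIAD, 4-nitrobenzoic acid, THF, 0 °C to rt; then K2CO3 (cat.), MeOH, rt
Reagents that add atoms: 4-nitrobenzoic acid, OC(=O)c1ccc(cc1)[N+](=O)[O-] (acyl group in 16; its oxygen atom stays on C-3 of 17)
Why: Mitsunobu reaction: SN2 displacement of the oxyphosphonium group by 4-nitrobenzoate inverts C-3 to (R) (SN2' attack would have to occur at the fully substituted C-5 and is disfavoured), and mild methanolysis of the activated ester then frees the trans alcohol.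

Step 12
Reactants: 17 (1R,4R)-4-ethenyl-3,5,5-trimethylcyclohex-2-en-1-ol; 18 but-3-en-2-one
Product: 19 (3E)-4-[(1R,4R)-4-hydroxy-2,6,6-trimethylcyclohex-2-en-1-yl]but-3-en-2-one
Conditions: 18 (5 equiv), second-generation Hoveyda–Grubbs catalyst RuCl2(H2IMes)(=CH-C6H4-2-O-i-Pr) (5 mol %), CH2Cl2, 40 °C
Reagents that add atoms: none
Why: Cross-metathesis of the terminal alkene with the electron-poor enone partner should be (E)-selective because the conjugated product does not re-enter the cycle, and the trisubstituted ring alkene is inert.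

Step 13
Reactants: 19 (3E)-4-[(1R,4R)-4-hydroxy-2,6,6-trimethylcyclohex-2-en-1-yl]but-3-en-2-one
Product: 20 (1E,3RS)-1-[(1R,4R)-4-hydroxy-2,6,6-trimethylcyclohex-2-en-1-yl]-3-methylpenta-1,4-dien-3-ol
Conditions: CH2=CHMgBr (3 equiv), THF, −20 to 0 °C; H2O
Reagents that add atoms: vinylmagnesium bromide, C=C[Mg]Br
Why: 1,2-Addition of the vinyl Grignard reagent to the methyl ketone (the first equivalent is consumed by the hydroxyl group); the new carbinol centre forms as both epimers and is removed again in step 14.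

Step 14
Reactants: 20 (1E,3RS)-1-[(1R,4R)-4-hydroxy-2,6,6-trimethylcyclohex-2-en-1-yl]-3-methylpenta-1,4-dien-3-ol
Product: 21 [(2E,4E)-5-[(1R,4R)-4-hydroxy-2,6,6-trimethylcyclohex-2-en-1-yl]-3-methylpenta-2,4-dien-1-yl](triphenyl)phosphonium bromide
Conditions: PPh3·HBr, MeOH, 0 °C to rt; crystallisation
Reagents that add atoms: triphenylphosphine hydrobromide, [Br-].c1ccc(cc1)[PH+](c1ccccc1)c1ccccc1
Why: Acid-promoted ionisation of the tertiary bis-allylic alcohol to a pentadienyl cation and capture by PPh3 at the unhindered terminus (allylic transposition, the standard C15 phosphonium salt formation) should give mainly the (2E,4E) salt, while the secondary ring carbinol ionises much more slowly under these mild conditions.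

Step 15
Reactants: 21 [(2E,4E)-5-[(1R,4R)-4-hydroxy-2,6,6-trimethylcyclohex-2-en-1-yl]-3-methylpenta-2,4-dien-1-yl](triphenyl)phosphonium bromide (2.1 equiv); 22 (2E,4E,6E)-2,7-dimethylocta-2,4,6-trienedial
Product: 24 (3R,6R,3'R,6'R)-ε,ε-carotene-3,3'-diol, via phosphorus ylide 23 (not isolated)
Conditions: NaOMe, MeOH/CH2Cl2, 0 °C to rt; then n-heptane, reflux, dark
Reagents that add atoms: none
Why: Two-fold Wittig olefination of the dialdehyde with the allylic ylide forms both C-11=C-12 bonds, and the (Z)-isomers formed alongside should be converted thermally into the all-(E) polyene, the thermodynamic isomer, without touching any stereocentre.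

## Compound list

1 | (2Z)-3-methylpent-2-en-4-yn-1-ol | C#C/C(C)=C\CO | starting material
2 | tert-butyl(dimethyl){[(2Z)-3-methylpent-2-en-4-yn-1-yl]oxy}silane | C#C/C(C)=C\CO[Si](C)(C)C(C)(C)C | intermediate
3 | [(3Z)-5-{[tert-butyl(dimethyl)silyl]oxy}-3-methylpent-3-en-1-yn-1-yl]lithium | [Li]C#C/C(C)=C\CO[Si](C)(C)C(C)(C)C | intermediate
4 | (4Z)-6-{[tert-butyl(dimethyl)silyl]oxy}-4-methylhex-4-en-2-yn-1-ol | OCC#C/C(C)=C\CO[Si](C)(C)C(C)(C)C | intermediate
5 | (2E,4Z)-6-{[tert-butyl(dimethyl)silyl]oxy}-4-methylhexa-2,4-dien-1-ol | OC/C=C/C(C)=C\CO[Si](C)(C)C(C)(C)C | intermediate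
6 | (2E,4Z)-6-{[tert-butyl(dimethyl)silyl]oxy}-4-methylhexa-2,4-dien-1-yl methyl carbonate | COC(=O)OC/C=C/C(C)=C\CO[Si](C)(C)C(C)(C)C | intermediate
7 | [(1-methoxy-2-methylprop-1-en-1-yl)oxy](trimethyl)silane | COC(O[Si](C)(C)C)=C(C)C | starting material
8 | methyl (3S)-3-[(2Z)-4-{[tert-butyl(dimethyl)silyl]oxy}but-2-en-2-yl]-2,2-dimethylpent-4-enoate | COC(=O)C(C)(C)[C@@H](C=C)/C(C)=C\CO[Si](C)(C)C(C)(C)C | intermediate
9 | (3S)-3-[(2Z)-4-{[tert-butyl(dimethyl)silyl]oxy}but-2-en-2-yl]-2,2-dimethylpent-4-en-1-ol | OCC(C)(C)[C@@H](C=C)/C(C)=C\CO[Si](C)(C)C(C)(C)C | intermediate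
10 | (3S)-3-[(2Z)-4-{[tert-butyl(dimethyl)silyl]oxy}but-2-en-2-yl]-2,2-dimethylpent-4-en-1-yl trifluoromethanesulfonate | O=S(=O)(OCC(C)(C)[C@@H](C=C)/C(C)=C\CO[Si](C)(C)C(C)(C)C)C(F)(F)F | intermediate
11 | tert-butyl{[(2Z,4S)-4-(1-iodo-2-methylpropan-2-yl)-3-methylhexa-2,5-dien-1-yl]oxy}dimethylsilane | ICC(C)(C)[C@@H](C=C)/C(C)=C\CO[Si](C)(C)C(C)(C)C | intermediate
12 | (2Z,4S)-4-(1-iodo-2-methylpropan-2-yl)-3-methylhexa-2,5-dien-1-ol | ICC(C)(C)[C@@H](C=C)/C(C)=C\CO | intermediate
13 | (2Z,4S)-4-(1-iodo-2-methylpropan-2-yl)-3-methylhexa-2,5-dienal | ICC(C)(C)[C@@H](C=C)/C(C)=C\C=O | intermediate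
14 | dichloro[(3S,4Z)-3-ethenyl-2,2,4-trimethyl-6-oxohex-4-en-1-yl]chromium | Cl[Cr](Cl)CC(C)(C)[C@@H](C=C)/C(C)=C\C=O | intermediate
15 | (1S,4R)-4-ethenyl-3,5,5-trimethylcyclohex-2-en-1-ol | CC1=C[C@@H](O)CC(C)(C)[C@H]1C=C | intermediate
16 | (1R,4R)-4-ethenyl-3,5,5-trimethylcyclohex-2-en-1-yl 4-nitrobenzoate | CC1=C[C@H](OC(=O)c2ccc(cc2)[N+](=O)[O-])CC(C)(C)[C@H]1C=C | intermediate
17 | (1R,4R)-4-ethenyl-3,5,5-trimethylcyclohex-2-en-1-ol | CC1=C[C@H](O)CC(C)(C)[C@H]1C=C | intermediate
18 | but-3-en-2-one | CC(=O)C=C | starting material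
19 | (3E)-4-[(1R,4R)-4-hydroxy-2,6,6-trimethylcyclohex-2-en-1-yl]but-3-en-2-one | CC(=O)/C=C/[C@H]1C(C)=C[C@H](O)CC1(C)C | intermediate
20 | (1E,3RS)-1-[(1R,4R)-4-hydroxy-2,6,6-trimethylcyclohex-2-en-1-yl]-3-methylpenta-1,4-dien-3-ol | C=CC(C)(O)/C=C/[C@H]1C(C)=C[C@H](O)CC1(C)C | intermediate
21 | [(2E,4E)-5-[(1R,4R)-4-hydroxy-2,6,6-trimethylcyclohex-2-en-1-yl]-3-methylpenta-2,4-dien-1-yl](triphenyl)phosphonium bromide | [Br-].C/C(=C\C[P+](c1ccccc1)(c1ccccc1)c1ccccc1)/C=C/[C@H]1C(C)=C[C@H](O)CC1(C)C | intermediate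
22 | (2E,4E,6E)-2,7-dimethylocta-2,4,6-trienedial | O=C/C(C)=C/C=C/C=C(C)/C=O | starting material
23 | (1R,4R)-3,5,5-trimethyl-4-[(1E,3E)-3-methyl-5-(triphenyl-λ5-phosphanylidene)penta-1,3-dien-1-yl]cyclohex-2-en-1-ol | C/C(=C\C=P(c1ccccc1)(c1ccccc1)c1ccccc1)/C=C/[C@H]1C(C)=C[C@H](O)CC1(C)C | intermediate
24 | (3R,6R,3'R,6'R)-ε,ε-carotene-3,3'-diol | CC1=C[C@H](O)CC(C)(C)[C@H]1/C=C/C(C)=C/C=C/C(C)=C/C=C/C=C(C)/C=C/C=C(C)/C=C/[C@H]1C(C)=C[C@H](O)CC1(C)C | target

## Step count and risks

Total step count: 15. Longest linear sequence: 15 steps (1 to 24; 7, 18 and 22 are purchased).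

Steps most likely to fail:

1. Step 10. The addition of the alkylchromium group to the aldehyde may differentiate the two faces only weakly, so that both C-3 epimers form and the inversion of step 11 no longer leads to one isomer. The fallback sets out from 15 (as the epimer mixture) and replaces inversion by hydride delivery. Oxidation with MnO2 in CH2Cl2 should give (4R)-4-ethenyl-3,5,5-trimethylcyclohex-2-en-1-one F1. Reduction with KBH(s-Bu)3 in THF at −78 °C should then bring hydride in anti to the axial methyl on C-1, that is on the vinyl-bearing face, and place the hydroxyl trans to the vinyl group. This comes back to the route at 17, and step 11 is not needed.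

2. Step 5. The bulky ketene acetal may attack the unsubstituted allyl terminus (linear ester), or enantioselectivity and the (Z)-alkene geometry may erode through allyl isomerisation. The fallback sets out from 5 and uses a sigmatropic rearrangement plus resolution. Heating 5 with trimethyl orthoisobutyrate and a trace of propanoic acid (Johnson–Claisen rearrangement) passes through tert-butyl{[(2Z,4E)-6-[(1-methoxy-2-methylprop-1-en-1-yl)oxy]-3-methylhexa-2,4-dien-1-yl]oxy}dimethylsilane F2 and should give racemic methyl (3RS)-3-[(2Z)-4-{[tert-butyl(dimethyl)silyl]oxy}but-2-en-2-yl]-2,2-dimethylpent-4-enoate F3. Separation of the enantiomers by preparative chromatography on a chiral stationary phase comes back to the route at 8.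

3. Step 12. Metathesis may be sluggish at the hindered, allylically branched vinyl group, so that self-metathesis of 18 and alkene migration by ruthenium hydrides take over. The fallback sets out from 17 and builds the chain by a Heck reaction. Coupling with ethyl (2E)-3-iodobut-2-enoate (Pd(OAc)2, Ag2CO3, DMF, 60 °C, via zerovalent palladium) should give ethyl (2E,4E)-5-[(1R,4R)-4-hydroxy-2,6,6-trimethylcyclohex-2-en-1-yl]-3-methylpenta-2,4-dienoate F4. Reduction with i-Bu2AlH in CH2Cl2 at −78 °C should give (2E,4E)-5-[(1R,4R)-4-hydroxy-2,6,6-trimethylcyclohex-2-en-1-yl]-3-methylpenta-2,4-dien-1-ol F5. Treatment with PPh3·HBr in MeOH comes back to the route at 21, and steps 13 and 14 are not needed.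

## Further compounds

F1 | step 10 | (4R)-4-ethenyl-3,5,5-trimethylcyclohex-2-en-1-one | CC1=CC(=O)CC(C)(C)[C@H]1C=C
F2 | step 5 | tert-butyl{[(2Z,4E)-6-[(1-methoxy-2-methylprop-1-en-1-yl)oxy]-3-methylhexa-2,4-dien-1-yl]oxy}dimethylsilane | COC(=C(C)C)OC/C=C/C(C)=C\CO[Si](C)(C)C(C)(C)C
F3 | step 5 | methyl (3RS)-3-[(2Z)-4-{[tert-butyl(dimethyl)silyl]oxy}but-2-en-2-yl]-2,2-dimethylpent-4-enoate | COC(=O)C(C)(C)C(C=C)/C(C)=C\CO[Si](C)(C)C(C)(C)C
F4 | step 12 | ethyl (2E,4E)-5-[(1R,4R)-4-hydroxy-2,6,6-trimethylcyclohex-2-en-1-yl]-3-methylpenta-2,4-dienoate | CCOC(=O)/C=C(C)/C=C/[C@H]1C(C)=C[C@H](O)CC1(C)C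
F5 | step 12 | (2E,4E)-5-[(1R,4R)-4-hydroxy-2,6,6-trimethylcyclohex-2-en-1-yl]-3-methylpenta-2,4-dien-1-ol | OC/C=C(C)/C=C/[C@H]1C(C)=C[C@H](O)CC1(C)C
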